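**Retrosynthetic overview**
- The spiro-cyclohexene has its side chain 1,3 to the spiro carbon C11, whereas a thermal Diels–Alder reaction of a myrcene-type diene with the α-methylene lactone would favour the 1,4-isomer. The ring is therefore built last: a radical three-component reaction puts an allyl group on C13 and a 2-substituted allyl group on C11 (anti to C8), and ring-closing metathesis then closes the cyclohexene.
- The ten-membered carbocycle is closed at the C4=C5 bond by ring-closing metathesis between a furanone isopropenyl group and a C6 vinyl group; the ring enforces the Z geometry.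
- The cis-fused γ-lactone (C6–C7 bond) comes from a zinc Barbier allylation of acrolein with a (Z)-2-(bromomethyl)enoate made by a Morita–Baylis–Hillman reaction and bromination.
- The 3(2H)-furanone comes from an acyl Sonogashira coupling and gold-catalysed cycloisomerisation; C8 is set by a proline aldol reaction and C10 by chelation-controlled ethynylation.
- Ring order: furanone, then γ-lactone, then ten-membered carbocycle, then spiro-cyclohexene; the angelate is attached last.

Assumption: the SMILES is read as (4Z,6S,7R,8R,10R,11S) in germacrane locants (C12 = lactone carbonyl, C13 = the exocyclic methylene carbon before annulation, C14/C15 = methyls), i.e. a cis-fused 12,6-lactone; these locants are used throughout.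

**Step 1**
Reactants: 1 acetone; 2 2,2-dimethoxyacetaldehyde
Product: 3 (4R)-4-hydroxy-5,5-dimethoxypentan-2-one
Conditions: (S)-proline (20 mol%), acetone as solvent, rt
Reagents that add atoms: none
Why: Proline-catalysed direct asymmetric aldol reaction; the (S)-proline enamine of acetone attacks the re face of the aldehyde through the hydrogen-bonded chair transition state, giving the (R)-carbinol that becomes C8.

**Step 2**
Reactants: 3 (4R)-4-hydroxy-5,5-dimethoxypentan-2-one; 4 ethynylmagnesium bromide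
Product: 5 (2R,4R)-1,1-dimethoxy-4-methylhex-5-yne-2,4-diol
Conditions: 4 (3 equiv), THF, −78 → −20 °C; aq. NH4Cl
Reagents that add atoms: none
Why: Chelation-controlled Grignard addition (Reetz 1,3-anti induction): the magnesium alkoxide chelates the ketone and the small acetylide attacks axially, trans to the equatorial C8 substituent, setting C10 as R; a moderate diastereomer ratio is expected and the minor syn diol is removed by chromatography.

**Step 3**
Reactants: 5 (2R,4R)-1,1-dimethoxy-4-methylhex-5-yne-2,4-diol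
Product: 6 (3R,5R)-5-[(tert-butyldimethylsilyl)oxy]-6,6-dimethoxy-3-methylhex-1-yn-3-ol
Conditions: TBSCl, imidazole, DMF, rt
Reagents that add atoms: tert-butyldimethylsilyl chloride, CC(C)(C)[Si](C)(C)Cl
Why: Selective silylation of the secondary alcohol; the tertiary propargylic alcohol does not react with TBSCl/imidazole and stays free for furanone formation.

**Step 4**
Reactants: 6 (3R,5R)-5-[(tert-butyldimethylsilyl)oxy]-6,6-dimethoxy-3-methylhex-1-yn-3-ol; 7 methacryloyl chloride
Product: 8 (6R,8R)-8-[(tert-butyldimethylsilyl)oxy]-6-hydroxy-9,9-dimethoxy-2,6-dimethylnon-1-en-4-yn-3-one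
Conditions: PdCl2(PPh3)2 (2 mol%), CuI (4 mol%), Et3N, THF, rt
Reagents that add atoms: none
Why: Acyl Sonogashira coupling of the terminal alkyne with the acid chloride gives the γ-hydroxy ynone; without an acyl-transfer catalyst the tertiary alcohol is not acylated.

**Step 5**
Reactants: 8 (6R,8R)-8-[(tert-butyldimethylsilyl)oxy]-6-hydroxy-9,9-dimethoxy-2,6-dimethylnon-1-en-4-yn-3-one
Product: 9 (2R)-2-[(2R)-2-[(tert-butyldimethylsilyl)oxy]-3,3-dimethoxypropyl]-2-methyl-5-(prop-1-en-2-yl)furan-3(2H)-one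
Conditions: [(4-CF3C6H4)3P]AuCl (5 mol%), AgOTf (5 mol%), toluene, rt
Reagents that add atoms: none
Why: Gold-catalysed cycloisomerisation of a γ-hydroxy ynone to a 3(2H)-furanone (water-assisted oxygen transposition, then cyclodehydration with the C10 hydroxyl oxygen becoming the ring oxygen), so the C10–O bond and its configuration are kept.

**Step 6**
Reactants: 9 (2R)-2-[(2R)-2-[(tert-butyldimethylsilyl)oxy]-3,3-dimethoxypropyl]-2-methyl-5-(prop-1-en-2-yl)furan-3(2H)-one
Product: 10 (2R)-2-[(tert-butyldimethylsilyl)oxy]-3-[(2R)-2-methyl-3-oxo-5-(prop-1-en-2-yl)-2,3-dihydrofuran-2-yl]propanal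
Conditions: LiBF4, MeCN/H2O (98:2), 60 °C
Reagents that add atoms: water, O
Why: Mild Lewis-acid-mediated acetal hydrolysis that leaves the silyl ether and the vinylogous ester intact; the α-silyloxy aldehyde is used directly to avoid epimerisation at C8.

**Step 7**
Reactants: 10 (2R)-2-[(tert-butyldimethylsilyl)oxy]-3-[(2R)-2-methyl-3-oxo-5-(prop-1-en-2-yl)-2,3-dihydrofuran-2-yl]propanal; 11 methyl acrylate
Product: 12 methyl (4R)-4-[(tert-butyldimethylsilyl)oxy]-3-hydroxy-2-methylidene-5-[(2R)-2-methyl-3-oxo-5-(prop-1-en-2-yl)-2,3-dihydrofuran-2-yl]pentanoate (both C3 epimers)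
Conditions: 11 (5 equiv), DABCO (1 equiv), MeOH, rt, 3 d
Reagents that add atoms: none
Why: Morita–Baylis–Hillman reaction; the new carbinol centre is formed as a mixture, which does not matter because it becomes an sp2 carbon in step 8.

**Step 8**
Reactants: 12 methyl (4R)-4-[(tert-butyldimethylsilyl)oxy]-3-hydroxy-2-methylidene-5-[(2R)-2-methyl-3-oxo-5-(prop-1-en-2-yl)-2,3-dihydrofuran-2-yl]pentanoate
Product: 13 methyl (2Z,4R)-2-(bromomethyl)-4-[(tert-butyldimethylsilyl)oxy]-5-[(2R)-2-methyl-3-oxo-5-(prop-1-en-2-yl)-2,3-dihydrofuran-2-yl]pent-2-enoate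
Conditions: NBS, Me2S, CH2Cl2, 0 °C → rt
Reagents that add atoms: N-bromosuccinimide, BrN1C(=O)CCC1=O
Why: Corey–Kim-type activation of the allylic alcohol and SN2′ attack of bromide (allylic transposition) give the thermodynamically preferred (Z)-2-(bromomethyl)enoate, with the C8 chain cis to CH2Br.

**Step 9**
Reactants: 13 methyl (2Z,4R)-2-(bromomethyl)-4-[(tert-butyldimethylsilyl)oxy]-5-[(2R)-2-methyl-3-oxo-5-(prop-1-en-2-yl)-2,3-dihydrofuran-2-yl]pent-2-enoate; 14 acrolein
Product: 16 (4S,5S)-4-{(1R)-1-[(tert-butyldimethylsilyl)oxy]-2-[(2R)-2-methyl-3-oxo-5-(prop-1-en-2-yl)-2,3-dihydrofuran-2-yl]ethyl}-5-ethenyl-3-methylidenedihydrofuran-2(3H)-one, via hydroxy ester 15 (not isolated)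
Conditions: 14 (3 equiv), Zn dust, THF/sat. aq. NH4Cl, 0 °C → rt; then PPTS (cat.), toluene, 50 °C
Reagents that add atoms: none
Why: Zinc-mediated Barbier allylation and lactonisation: the γ-substituent cis to CH2Zn sits axial in the six-membered chair transition state, giving the syn adduct and hence the cis-lactone (C6 S); the face of C7 is set by C8, whose hydrogen eclipses the alkene (allylic 1,3-strain) so that acrolein adds anti to the C9 chain; the vinylogous-ester carbonyl of the furanone is not attacked.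

**Step 10**
Reactants: 16 (4S,5S)-4-{(1R)-1-[(tert-butyldimethylsilyl)oxy]-2-[(2R)-2-methyl-3-oxo-5-(prop-1-en-2-yl)-2,3-dihydrofuran-2-yl]ethyl}-5-ethenyl-3-methylidenedihydrofuran-2(3H)-one
Product: 17 (4Z,6S,7S,8R,10R)-8-[(tert-butyldimethylsilyl)oxy]-3,10-epoxy-1-oxogermacra-2,4,11(13)-trien-12,6-olide
Conditions: second-generation Hoveyda–Grubbs catalyst RuCl2(H2IMes)(=CH-C6H4-2-OiPr) (15 mol%), toluene (1 mM), 80 °C
Reagents that add atoms: none
Why: Ring-closing metathesis between the C6 vinyl and the furanone isopropenyl group closes the ten-membered carbocycle; the medium ring can only hold the cis (4Z) trisubstituted alkene, and the electron-poor 1,1-disubstituted lactone methylene does not take part.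

**Step 11**
Reactants: 18 2-methylprop-2-en-1-ol; 19 1-bromo-3-methylbut-2-ene
Product: 21 6-methyl-2-methylidenehept-5-en-1-ol, via dilithium dianion 20 (not isolated)
Conditions: n-BuLi (2.2 equiv), TMEDA, Et2O, 0 °C → rt; then 19, −78 °C → rt
Reagents that add atoms: n-butyllithium, [Li]CCCC (supplies the lithium of 20 only)
Why: Allylic deprotonation of the lithium alkoxide gives the alkoxide-stabilised allyl dianion, which is alkylated at carbon by the primary allylic bromide (SN2).

**Step 12**
Reactants: 21 6-methyl-2-methylidenehept-5-en-1-ol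
Product: 23 [(6-methyl-2-methylidenehept-5-en-1-yl)sulfonyl]benzene, via allylic mesylate 22 (not isolated)
Conditions: MsCl, Et3N, CH2Cl2, 0 °C; then PhSO2Na, DMF, rt
Reagents that add atoms: methanesulfonyl chloride, CS(=O)(=O)Cl (stays in 22 only); sodium benzenesulfinate, [Na+].[O-]S(=O)c1ccccc1
Why: Mesylation followed by SN2 displacement with sulfinate (S-alkylation) gives the allyl sulfone used as radical allyl-transfer reagent.

**Step 13**
Reactants: 17 (4Z,6S,7S,8R,10R)-8-[(tert-butyldimethylsilyl)oxy]-3,10-epoxy-1-oxogermacra-2,4,11(13)-trien-12,6-olide; 24 potassium allyltrifluoroborate; 23 [(6-methyl-2-methylidenehept-5-en-1-yl)sulfonyl]benzene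
Product: 25 (4Z,6S,7S,8R,10R,11S)-8-[(tert-butyldimethylsilyl)oxy]-11-(6-methyl-2-methylidenehept-5-en-1-yl)-13-(prop-2-en-1-yl)-3,10-epoxy-1-oxogermacra-2,4-dien-12,6-olide
Conditions: 24 (3 equiv), 23 (5 equiv), [Ir(dF(CF3)ppy)2(dtbbpy)]PF6 (2 mol%), acetone, blue LEDs, rt
Reagents that add atoms: none
Why: Proposed new method: the excited trivalent iridium photocatalyst oxidises the allyltrifluoroborate to the allyl radical, which as a nucleophilic radical adds to the unhindered, most electron-poor alkene, the exocyclic CH2 of the α-methylene lactone (C13–C bond); the resulting electrophilic tertiary radical at C11 is polarity-matched to the electron-rich 1,1-disubstituted alkene of 23 and is allylated by addition and β-fragmentation (SH2′) on the convex lactone face anti to the C8 substituent, which sets the quaternary centre C11 as S; the expelled PhSO2 radical is reduced to sulfinate by divalent iridium, closing a redox-neutral cycle; the closest known reaction types are the three-component radical coupling of a radical precursor, an acrylate and an allylstannane or allyl sulfone (Giese addition then Keck-type allyl transfer) and photoredox Giese additions of organotrifluoroborates.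

**Step 14**
Reactants: 25 (4Z,6S,7S,8R,10R,11S)-8-[(tert-butyldimethylsilyl)oxy]-11-(6-methyl-2-methylidenehept-5-en-1-yl)-13-(prop-2-en-1-yl)-3,10-epoxy-1-oxogermacra-2,4-dien-12,6-olide
Product: 26 (4Z,6S,7S,8R,10R,11S)-8-[(tert-butyldimethylsilyl)oxy]-3,10-epoxy-1-oxogermacra-2,4-dien-12,6-olide with C11 as spiro atom of the ring C11–C13H2–CH2–CH=C(CH2CH2CH=CMe2)–CH2–C11
Conditions: second-generation Grubbs catalyst RuCl2(H2IMes)(PCy3)(=CHPh) (5 mol%), CH2Cl2, 40 °C
Reagents that add atoms: none
Why: Ring-closing metathesis of the monosubstituted and the 1,1-disubstituted terminal alkenes gives the six-membered trisubstituted cyclohexene; all other alkenes are trisubstituted, ring-locked or conjugated and do not react, and no stereocentre is touched.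

**Step 15**
Reactants: 26 spiro-lactone tert-butyldimethylsilyl ether (as in step 14)
Product: 27 (4Z,6S,7R,8R,10R,11S)-8-hydroxy-3,10-epoxy-1-oxogermacra-2,4-dien-12,6-olide with C11 as spiro atom of the ring C11–C13H2–CH2–CH=C(CH2CH2CH=CMe2)–CH2–C11
Conditions: HF·pyridine, pyridine, THF, 0 °C → rt
Reagents that add atoms: none
Why: Fluoride-mediated desilylation under buffered, non-basic conditions, which avoids base-induced translactonisation to the 8,12-olide and HF addition to the alkenes (the C7 descriptor changes from S to R only because the priority of C8 changes).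

**Step 16**
Reactants: 27 spiro-lactone alcohol (as in step 15); 28 (2Z)-2-methylbut-2-enoic acid (angelic acid)
Product: 30 target CNP0226905.2, via mixed anhydride 29 (not isolated)
Conditions: 28, 2,4,6-Cl3C6H2COCl, Et3N, toluene, rt; then 27, 75 °C
Reagents that add atoms: 2,4,6-trichlorobenzoyl chloride, O=C(Cl)c1c(Cl)cc(Cl)cc1Cl (stays in 29 only)
Why: Yamaguchi esterification through the mixed anhydride, run without a nucleophilic amine catalyst so that the angelate does not isomerise to the tiglate; the alcohol attacks the unhindered angeloyl carbonyl, with retention at C8.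

**Compound list**
1 | acetone | CC(C)=O | starting material
2 | 2,2-dimethoxyacetaldehyde | COC(OC)C=O | starting material
3 | (4R)-4-hydroxy-5,5-dimethoxypentan-2-one | O[C@@H](C(OC)OC)CC(C)=O | intermediate
4 | ethynylmagnesium bromide | C#C[Mg]Br | starting material
5 | (2R,4R)-1,1-dimethoxy-4-methylhex-5-yne-2,4-diol | O[C@@H](C(OC)OC)C[C@@](C#C)(C)O | intermediate
6 | (3R,5R)-5-[(tert-butyldimethylsilyl)oxy]-6,6-dimethoxy-3-methylhex-1-yn-3-ol | CC(C)(C)[Si](C)(C)O[C@@H](C(OC)OC)C[C@@](C#C)(C)O | intermediate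
7 | methacryloyl chloride | CC(=C)C(Cl)=O | starting material
8 | (6R,8R)-8-[(tert-butyldimethylsilyl)oxy]-6-hydroxy-9,9-dimethoxy-2,6-dimethylnon-1-en-4-yn-3-one | CC(C)(C)[Si](C)(C)O[C@@H](C(OC)OC)C[C@@](C#CC(=O)C(C)=C)(C)O | intermediate
9 | (2R)-2-[(2R)-2-[(tert-butyldimethylsilyl)oxy]-3,3-dimethoxypropyl]-2-methyl-5-(prop-1-en-2-yl)furan-3(2H)-one | CC(C)(C)[Si](C)(C)O[C@@H](C(OC)OC)C[C@@]1(C)OC(=CC1=O)C(C)=C | intermediate
10 | (2R)-2-[(tert-butyldimethylsilyl)oxy]-3-[(2R)-2-methyl-3-oxo-5-(prop-1-en-2-yl)-2,3-dihydrofuran-2-yl]propanal | CC(C)(C)[Si](C)(C)O[C@@H](C=O)C[C@@]1(C)OC(=CC1=O)C(C)=C | intermediate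
11 | methyl acrylate | C=CC(=O)OC | starting material
12 | methyl (4R)-4-[(tert-butyldimethylsilyl)oxy]-3-hydroxy-2-methylidene-5-[(2R)-2-methyl-3-oxo-5-(prop-1-en-2-yl)-2,3-dihydrofuran-2-yl]pentanoate (C3 epimers) | CC(C)(C)[Si](C)(C)O[C@@H](C(O)C(=C)C(=O)OC)C[C@@]1(C)OC(=CC1=O)C(C)=C | intermediate
13 | methyl (2Z,4R)-2-(bromomethyl)-4-[(tert-butyldimethylsilyl)oxy]-5-[(2R)-2-methyl-3-oxo-5-(prop-1-en-2-yl)-2,3-dihydrofuran-2-yl]pent-2-enoate | CC(C)(C)[Si](C)(C)O[C@@H](/C=C(\CBr)C(=O)OC)C[C@@]1(C)OC(=CC1=O)C(C)=C | intermediate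
14 | acrolein | C=CC=O | starting material
15 | methyl (3S,4S)-3-{(1R)-1-[(tert-butyldimethylsilyl)oxy]-2-[(2R)-2-methyl-3-oxo-5-(prop-1-en-2-yl)-2,3-dihydrofuran-2-yl]ethyl}-4-hydroxy-2-methylidenehex-5-enoate | C=C[C@H](O)[C@H](C(=C)C(=O)OC)[C@H](O[Si](C)(C)C(C)(C)C)C[C@@]1(C)OC(=CC1=O)C(C)=C | intermediate
16 | (4S,5S)-4-{(1R)-1-[(tert-butyldimethylsilyl)oxy]-2-[(2R)-2-methyl-3-oxo-5-(prop-1-en-2-yl)-2,3-dihydrofuran-2-yl]ethyl}-5-ethenyl-3-methylidenedihydrofuran-2(3H)-one | C=C[C@@H]2OC(=O)C(=C)[C@@H]2[C@H](O[Si](C)(C)C(C)(C)C)C[C@@]1(C)OC(=CC1=O)C(C)=C | intermediate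
17 | (4Z,6S,7S,8R,10R)-8-[(tert-butyldimethylsilyl)oxy]-3,10-epoxy-1-oxogermacra-2,4,11(13)-trien-12,6-olide | CC(C)(C)[Si](C)(C)O[C@@H]1C[C@@]2(C)OC(=CC2=O)/C(C)=C\[C@@H]2OC(=O)C(=C)[C@@H]21 | intermediate
18 | 2-methylprop-2-en-1-ol | CC(=C)CO | starting material
19 | 1-bromo-3-methylbut-2-ene | CC(C)=CCBr | starting material
20 | dilithium dianion of 2-methylprop-2-en-1-ol | [Li+].[Li+].[CH2-]C(=C)C[O-] | intermediate
21 | 6-methyl-2-methylidenehept-5-en-1-ol | C=C(CO)CCC=C(C)C | intermediate
22 | 6-methyl-2-methylidenehept-5-en-1-yl methanesulfonate | C=C(COS(C)(=O)=O)CCC=C(C)C | intermediate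
23 | [(6-methyl-2-methylidenehept-5-en-1-yl)sulfonyl]benzene | C=C(CS(=O)(=O)c1ccccc1)CCC=C(C)C | intermediate
24 | potassium allyltrifluoroborate | [K+].C=CC[B-](F)(F)F | starting material
25 | (4Z,6S,7S,8R,10R,11S)-8-[(tert-butyldimethylsilyl)oxy]-11-(6-methyl-2-methylidenehept-5-en-1-yl)-13-(prop-2-en-1-yl)-3,10-epoxy-1-oxogermacra-2,4-dien-12,6-olide | CC(C)(C)[Si](C)(C)O[C@@H]1C[C@@]2(C)OC(=CC2=O)/C(C)=C\[C@@H]2OC(=O)[C@@](CCC=C)(CC(=C)CCC=C(C)C)[C@@H]21 | intermediate
26 | (4Z,6S,7S,8R,10R,11S)-8-[(tert-butyldimethylsilyl)oxy]-3,10-epoxy-1-oxogermacra-2,4-dien-12,6-olide, C11 spiro to 3-(4-methylpent-3-en-1-yl)cyclohex-3-ene (ring C11–C13H2–CH2–CH=C(R)–CH2) | CC(C)(C)[Si](C)(C)O[C@@H]1C[C@@]2(C)OC(=CC2=O)/C(C)=C\[C@@H]2OC(=O)[C@]3(CCC=C(CCC=C(C)C)C3)[C@@H]21 | intermediate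
27 | (4Z,6S,7R,8R,10R,11S)-8-hydroxy analogue of 26 (free C8 alcohol) | O[C@@H]1C[C@@]2(C)OC(=CC2=O)/C(C)=C\[C@@H]2OC(=O)[C@]3(CCC=C(CCC=C(C)C)C3)[C@@H]21 | intermediate
28 | (2Z)-2-methylbut-2-enoic acid (angelic acid) | C/C=C(/C)C(=O)O | starting material
29 | (2Z)-2-methylbut-2-enoic 2,4,6-trichlorobenzoic anhydride | C/C=C(/C)C(=O)OC(=O)c1c(Cl)cc(Cl)cc1Cl | intermediate
30 | CNP0226905.2: (4Z,6S,7R,8R,10R,11S)-8-[(2Z)-2-methylbut-2-enoyloxy]-3,10-epoxy-1-oxogermacra-2,4-dien-12,6-olide, C11 spiro to 3-(4-methylpent-3-en-1-yl)cyclohex-3-ene | C/C=C(/C)C(=O)O[C@@H]1C[C@@]2(C)OC(=CC2=O)/C(C)=C\[C@@H]2OC(=O)[C@]3(CCC=C(CCC=C(C)C)C3)[C@@H]21 | target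

**Step count**
Total: 16 steps. Longest linear sequence: 14 steps (steps 1–10 and 13–16); steps 11–12 make the side-chain sulfone.

**Three steps most likely to fail**

Step 13 (radical carbo-diallylation). The allyl radical is stabilised and adds slowly, and the C11 radical can be reduced to the enolate before it is allylated. The fallback sets out from 17 and comes back at 25 by two-electron chemistry. Allylmagnesium bromide with CuBr·SMe2 and Me3SiCl in THF at −78 °C delivers the allyl group 1,4 to the exocyclic methylene and gives the trimethylsilyl ketene acetal F5. F5 is then alkylated at C11, again anti to C8, with 2-(bromomethyl)-6-methylhepta-1,5-diene F6 (from 21 with PBr3) under fluoride activation with Bu4N[Ph3SiF2], which gives 25.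

Step 10 (macrocyclising metathesis). Initiation at the hindered C6 vinyl group next to the lactone oxygen may be slow, and dimers may form. The fallback sets out from 13 and comes back at 17 by relay ring-closing metathesis. In the zinc Barbier reaction acrolein is replaced by (2E)-octa-2,7-dienal F2, made by a Wittig reaction of commercial hex-5-enal with Ph3P=CHCHO. This gives, through the relay hydroxy ester F3, the relay lactone F4, which carries a (1E)-hepta-1,6-dienyl group on C6. The second-generation Hoveyda–Grubbs catalyst loads at the remote terminal alkene, expels cyclopentene to place the ruthenium alkylidene on C5, and closes onto the isopropenyl group to give 17.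

Step 9 (Barbier allylation). The syn/anti ratio and the face selection by C8 may be insufficient with zinc. The fallback sets out from 13 and comes back at 16. Bromide 13 is converted with B2pin2, Pd2(dba)3 and KOAc into the pinacol allylboronate F1, which keeps the trisubstituted alkene geometry. Sc(OTf)3-catalysed allylboration of 14 then proceeds through a closed six-membered transition state that is stereospecific for the syn adduct 15, and 15 lactonises to 16. If the C8-controlled face selection is the problem, a chiral phosphoric acid catalyst can be used in this allylboration to impose it.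

**Further compounds**
F1 | step 9 | methyl (2E,4R)-4-[(tert-butyldimethylsilyl)oxy]-5-[(2R)-2-methyl-3-oxo-5-(prop-1-en-2-yl)-2,3-dihydrofuran-2-yl]-2-[(4,4,5,5-tetramethyl-1,3,2-dioxaborolan-2-yl)methyl]pent-2-enoate | CC(C)(C)[Si](C)(C)O[C@@H](/C=C(\CB1OC(C)(C)C(C)(C)O1)C(=O)OC)C[C@@]1(C)OC(=CC1=O)C(C)=C
F2 | step 10 | (2E)-octa-2,7-dienal | C=CCCC/C=C/C=O
F3 | step 10 | methyl (3S,4S,5E)-3-{(1R)-1-[(tert-butyldimethylsilyl)oxy]-2-[(2R)-2-methyl-3-oxo-5-(prop-1-en-2-yl)-2,3-dihydrofuran-2-yl]ethyl}-4-hydroxy-2-methylideneundeca-5,10-dienoate | C=CCCC/C=C/[C@H](O)[C@H](C(=C)C(=O)OC)[C@H](O[Si](C)(C)C(C)(C)C)C[C@@]1(C)OC(=CC1=O)C(C)=C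
F4 | step 10 | (4S,5S)-4-{(1R)-1-[(tert-butyldimethylsilyl)oxy]-2-[(2R)-2-methyl-3-oxo-5-(prop-1-en-2-yl)-2,3-dihydrofuran-2-yl]ethyl}-5-[(1E)-hepta-1,6-dien-1-yl]-3-methylidenedihydrofuran-2(3H)-one | C=CCCC/C=C/[C@@H]2OC(=O)C(=C)[C@@H]2[C@H](O[Si](C)(C)C(C)(C)C)C[C@@]1(C)OC(=CC1=O)C(C)=C
F5 | step 13 | trimethylsilyl ketene acetal of the 13-allyl lactone derived from 17 (C11=C12 enol silyl ether, C11 bearing but-3-en-1-yl) | CC(C)(C)[Si](C)(C)O[C@@H]1C[C@@]2(C)OC(=CC2=O)/C(C)=C\[C@@H]2OC(O[Si](C)(C)C)=C(CCC=C)[C@@H]21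
F6 | step 13 | 2-(bromomethyl)-6-methylhepta-1,5-diene | C=C(CBr)CCC=C(C)C
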